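Ring A (C1–C5, C10; clerodane numbering) is cut at C1–C2 and C3–C4: C2–C3 becomes ethylene, while C1 and C4 remain as trans-diequatorial arms on the C5–C10 edge of a fully oxygenated ring B. The key step exploits that C4 carries the exocyclic methylene C18 and C1 an oxygen: a 4-alkynal (formyl C1 on C10, ethynyl C4≡C18 on C5) and ethylene undergo a rhodium-catalysed [4+2] annulation that closes ring A as the 4-methylenecyclohexanone, forming both C–C bonds at once. Ring B comes from a catalytic enantioselective Diels–Alder reaction; a temporary lactone/lactol ring between C1 and O11 steers its stereochemistry, and a furan masks the butenolide.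

Key step: step 15

Numbering and faces: ring A = C1–C5 and C10, ring B = C5–C10, C17 = methyl on C8, C18 = CH2 on C4, C19 = methyl on C5, C20 = methyl on C9, C11–C16 = side chain; β is the face of C19 and C20, α the opposite face.
Assumption: the (R)-configured oxazaborolidinium ion is taken to shield the enal face that leads to 4 (formyl C–H···O binding model); the antipodal catalyst would be used if the sense proved opposite.
Remark: C5 and C8 of 4 are written for the formyl-endo adduct; both centres are erased in steps 6 and 7, so the exo adduct serves equally.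

Step 1
Reactants: 1 (E)-hex-4-en-3-one
Product: 2 (2Z,4E)-3-(triisopropylsilyloxy)hexa-2,4-diene
Conditions: LiHMDS, THF, −78 °C; TIPSOTf
Reagents that add atoms: triisopropylsilyl triflate, CC(C)[Si](OS(=O)(=O)C(F)(F)F)(C(C)C)C(C)C
Why: Kinetic α′-deprotonation of the enone and O-silylation (silyl dienol ether formation) should give the cross-conjugated 2-siloxydiene, the Z enolate placing both methyl groups on the outside of the diene.

Step 2
Reactants: 2 (2Z,4E)-3-(triisopropylsilyloxy)hexa-2,4-diene; 3 ethyl (E)-3-methyl-4-oxobut-2-enoate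
Product: 4 ethyl 6-formyl-2,5,6-trimethyl-3-(triisopropylsilyloxy)cyclohex-3-ene-1-carboxylate (C10: CO2Et β; C9: CH3 β and CHO α)
Conditions: (R)-3,3-diphenyl-1-(o-tolyl)tetrahydro-1H,3H-pyrrolo[1,2-c][1,3,2]oxazaborole·HNTf2 (20 mol %), CH2Cl2, −78 to −40 °C
Reagents that add atoms: none
Why: Catalytic enantioselective Diels–Alder reaction (Corey oxazaborolidinium activation of the formyl group): the nucleophilic enol-ether terminus C5 bonds to C10, the carbon β to the activated aldehyde, so that C9 becomes the quaternary centre; the E geometry of 3 fixes C20 cis to the C10 ester and trans to C11, and the catalyst shields one enal face to set C9 and C10 absolutely.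

Step 3
Reactants: 4 Diels–Alder adduct; 5 3-(bromomethyl)furan
Product: 7 C11 carbinol (both C11 epimers) ethyl 6-[2-(furan-3-yl)-1-hydroxyethyl]-2,5,6-trimethyl-3-(triisopropylsilyloxy)cyclohex-3-ene-1-carboxylate, via (furan-3-ylmethyl)zinc bromide 6 (not isolated)
Conditions: Zn dust, LiCl, THF, 0 °C; then 4, −20 to 0 °C; cold aq. NH4Cl
Reagents that add atoms: none
Why: Barbier-type addition of a benzylic-type organozinc (LiCl-assisted zinc insertion into the bromide) to the hindered aldehyde is chemoselective over the ester and silyl enol ether; the new C11 centre is not controlled and is erased in step 4.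

Step 4
Reactants: 7 C11 carbinol
Product: 8 C11 ketone ethyl 6-[(furan-3-yl)acetyl]-2,5,6-trimethyl-3-(triisopropylsilyloxy)cyclohex-3-ene-1-carboxylate
Conditions: Dess–Martin periodinane, NaHCO3, CH2Cl2, 0 °C to rt
Reagents that add atoms: none
Why: Dess–Martin oxidation of the hindered secondary alcohol under buffered conditions leaves the silyl enol ether, ester and furan untouched.

Step 5
Reactants: 8 C11 ketone
Product: 10 trans-fused γ-lactone (C1 carbonyl, ring oxygen on C11, 11S) carrying the C6 silyl enol ether, via (11S)-hydroxy ester 9 (not isolated)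
Conditions: (R)-1-methyl-3,3-diphenyltetrahydro-1H,3H-pyrrolo[1,2-c][1,3,2]oxazaborole [(R)-Me-CBS, 20 mol %], catecholborane, toluene, −78 °C; work-up; then PPTS (cat.), toluene, 4 Å MS, 80 °C
Reagents that add atoms: none
Why: Corey–Bakshi–Shibata reduction, in which quaternary C9 is the large and the furylmethyl arm the small substituent, should give the (11S)-alcohol by reagent control, and acid-catalysed transesterification then closes the trans-fused γ-lactone that holds C1 and C11 equatorial and C20 axial for the following steps.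

Step 6
Reactants: 10 silyl enol ether lactone
Product: 11 lactone enone (C6 ketone, C7=C8)
Conditions: Pd(OAc)2 (1.1 equiv), MeCN, 40 °C
Reagents that add atoms: none
Why: Saegusa–Ito oxidation: palladation of the regiodefined silyl enol ether at C7 and β-hydride elimination of H8 give the C7=C8 enone without touching C5.

Step 7
Reactants: 11 lactone enone
Product: 13 5α-ethynyl lactone enone (C19 β), via lithium dienolate 12 (not isolated)
Conditions: LiHMDS, THF, −78 °C; TMS-EBX, Bu4NF, −78 °C to rt
Reagents that add atoms: 1-[(trimethylsilyl)ethynyl]-1,2-benziodoxol-3(1H)-one (TMS-EBX), C[Si](C)(C)C#CI1OC(=O)c2ccccc12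
Why: Electrophilic α-alkynylation of a ketone enolate with an ethynylbenziodoxolone (conjugate addition to the alkynyl iodane, loss of iodoarene, 1,2-shift of the carbene) creates the quaternary C5; the reagent approaches the lactone-locked dienolate from the α face, anti to the axial C20 methyl, leaving C19 β.

Step 8
Reactants: 13 5α-ethynyl lactone enone
Product: 14 6β-hydroxy lactol (C1 hemiacetal, anomers)
Conditions: i-Bu2AlH (3.5 equiv), CH2Cl2, −78 °C; Rochelle salt
Reagents that add atoms: none
Why: DIBAL delivers hydride 1,2 to the enone from the α face, anti to the axial C19 methyl of the locked ring, to give the equatorial 6β-alcohol, and at −78 °C reduces the lactone only as far as the lactol (tetrahedral aluminate).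

Step 9
Reactants: 14 6β-hydroxy lactol
Product: 15 6β-acetoxy lactol acetate (anomers)
Conditions: Ac2O, pyridine, DMAP, CH2Cl2, rt
Reagents that add atoms: acetic anhydride, CC(=O)OC(C)=O
Why: DMAP-catalysed acetylation of the allylic and the hemiacetal hydroxyl groups installs the final C6 acetate and keeps the bicyclic conformational lock as a lactol acetate.

Step 10
Reactants: 15 6β-acetoxy lactol acetate
Product: 16 7α,8α-diol
Conditions: OsO4 (5 mol %), NMO, acetone–H2O, rt
Reagents that add atoms: osmium tetroxide, O=[Os](=O)(=O)=O; N-methylmorpholine N-oxide, C[N+]1([O-])CCOCC1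
Why: Upjohn dihydroxylation: OsO4 adds syn to C7=C8 from the α face, anti to the allylic 6β-acetate (Kishi model) and to the axial C19 and C20 methyls of the lactol-locked ring, setting 7α-OH and 8α-OH; alkyne and furan react much more slowly.

Step 11
Reactants: 16 7α,8α-diol
Product: 17 7α-isobutyrate (8α-OH free)
Conditions: i-PrCOCl, pyridine, DMAP (cat.), CH2Cl2, 0 °C
Reagents that add atoms: isobutyryl chloride, CC(C)C(=O)Cl
Why: Acylation distinguishes the secondary equatorial 7-OH from the hindered tertiary axial 8-OH, which stays free as in the target.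

Step 12
Reactants: 17 7α-isobutyrate lactol acetate
Product: 18 lactol (C1 hemiacetal) with 6β-OAc and 7α-O-isobutyryl
Conditions: N2H4·HOAc, DMF, rt
Reagents that add atoms: none
Why: Chemoselective aminolysis of the anomeric (acylal-type) acetate by hydrazine acetate, a standard carbohydrate deprotection, leaves the ordinary acetate and isobutyrate in place.

Step 13
Reactants: 18 lactol
Product: 20 open-chain C1 N,N-dimethylhydrazone 11-acetate, via hydroxy hydrazone 19 (not isolated)
Conditions: Me2NNH2, EtOH, 50 °C; evaporate; Ac2O, pyridine, DMAP, rt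
Reagents that add atoms: 1,1-dimethylhydrazine, CN(C)N; acetic anhydride, CC(=O)OC(C)=O
Why: Hydrazone formation traps the open hydroxy-aldehyde tautomer of the lactol at C1 and thereby frees 11-OH, which is acetylated to its final form while the tertiary 8-OH does not react.

Step 14
Reactants: 20 dimethylhydrazone 11-acetate
Product: 21 alkynal (C1 formyl β on C10, ethynyl α on C5)
Conditions: CuCl2, THF–aq. phosphate buffer (pH 7), rt
Reagents that add atoms: water, O
Why: Copper-promoted neutral hydrolysis of the N,N-dimethylhydrazone (Corey–Knapp) releases the aldehyde without touching the esters, and the equatorial formyl group at C10 is the stable epimer.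

Step 15
Reactants: 21 alkynal; 22 ethylene
Product: 23 ring A ketone (1-oxo-4(18)-ene trans-decalin)
Conditions: [Rh(Ph2PCH2CH2PPh2)]2(BF4)2 (10 mol %), ethylene (5 atm), CH2Cl2, 40 °C
Reagents that add atoms: none
Why: Proposed new method: oxidative addition of the formyl C1–H bond to cationic monovalent rhodium, cis-hydrorhodation of the chelated C4≡C18 alkyne (H to C18, Rh to C4) to a five-membered acyl(alkenyl)rhodacycle, migratory insertion of ethylene and C–C reductive elimination should form C1–C2 and C3–C4 in one operation; the closest known reaction type is the rhodium-catalysed [4+2] annulation of 4-alkynals with alkynes and with acrylamides, extended here to ethylene, itself a good partner in intermolecular hydroacylation. Ring A closes as a formal (4+2) annulation: the rhodacycle forms by exo hydrometalation (rhodium at the internal alkyne carbon, C18 left outside as the methylene) and the six-membered ring by reductive elimination from a seven-membered rhodacycle. No stereocentre is created, since C1 and C4 are trigonal; the trans ring fusion is inherited from the trans-diequatorial formyl and ethynyl groups set at C10 and C5 in steps 2 and 7. The step needs ethylene insertion to outrun trans-hydroacylation to a cyclopentenone, plain hydroacylation of ethylene and decarbonylation; alkyne chelation, the gauche relation of the two arms on the chair of ring B (all large groups equatorial) and ethylene pressure should secure this, and no other reactive alkene or aldehyde is present.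

Step 16
Reactants: 23 ring A ketone
Product: 24 1α-alcohol
Conditions: SmI2, THF–H2O, 0 °C
Reagents that add atoms: none
Why: Single-electron (ketyl) reduction by SmI2 with water as proton donor is governed by product stability rather than by hydride approach, so the hydroxyl should take the equatorial 1α position and the hydrogen the axial site flanked by the C19 and C20 methyls; the esters, the isolated alkene and the furan are inert.

Step 17
Reactants: 24 1α-alcohol
Product: 25 1α,6β,11-triacetate 7α-isobutyrate furan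
Conditions: Ac2O, pyridine, DMAP, CH2Cl2, rt
Reagents that add atoms: acetic anhydride, CC(=O)OC(C)=O
Why: DMAP-catalysed acetylation of the secondary 1α-OH with retention, the tertiary 8-OH again remaining free.

Step 18
Reactants: 25 furan triacetate
Product: 27 16-hydroxy-15,16-olide (γ-hydroxybutenolide, C16 epimers), via furan endoperoxide 26 (not isolated)
Conditions: O2, hν (visible), 5,10,15,20-tetraphenylporphyrin (cat.), i-Pr2NEt, CH2Cl2, −78 °C
Reagents that add atoms: dioxygen, O=O
Why: [4+2] cycloaddition of singlet oxygen to the furan and base-induced fragmentation of the endoperoxide (Kornblum–DeLaMare type), in which the hindered amine removes the less hindered H15, should give the β-substituted γ-hydroxybutenolide regioselectively, the hindered 1,1-disubstituted alkene reacting far more slowly.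

Step 19
Reactants: 27 γ-hydroxybutenolide
Product: 29 CNP0266716.1, via sodium hydroxy-enoate 28 (not isolated)
Conditions: NaBH4, EtOH, 0 °C; then 1 M HCl
Reagents that add atoms: none
Why: Borohydride reduces the aldehyde of the ring-opened hydroxybutenolide and acidification lactonises the Z hydroxy acid to the 15,16-olide; the esters survive the short reaction at 0 °C.

Compound list
1 | (E)-hex-4-en-3-one | CCC(=O)/C=C/C | starting material
2 | (2Z,4E)-3-(triisopropylsilyloxy)hexa-2,4-diene | C/C=C(O[Si](C(C)C)(C(C)C)C(C)C)/C=C/C | intermediate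
3 | ethyl (E)-3-methyl-4-oxobut-2-enoate | CCOC(=O)/C=C(\C)C=O | starting material
4 | ethyl 6-formyl-2,5,6-trimethyl-3-(triisopropylsilyloxy)cyclohex-3-ene-1-carboxylate (C10: CO2Et β, H α; C9: CH3 β, CHO α; C5 and C8 methyls α) | CCOC(=O)[C@H]1[C@H](C)C(O[Si](C(C)C)(C(C)C)C(C)C)=C[C@H](C)[C@]1(C)C=O | intermediate
5 | 3-(bromomethyl)furan | BrCc1ccoc1 | starting material
6 | (furan-3-ylmethyl)zinc bromide (not isolated) | Br[Zn]Cc1ccoc1 | intermediate
7 | ethyl 6-[2-(furan-3-yl)-1-hydroxyethyl]-2,5,6-trimethyl-3-(triisopropylsilyloxy)cyclohex-3-ene-1-carboxylate (C11 epimers; ring as in 4) | CCOC(=O)[C@H]1[C@H](C)C(O[Si](C(C)C)(C(C)C)C(C)C)=C[C@H](C)[C@]1(C)C(O)Cc1ccoc1 | intermediate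
8 | ethyl 6-[(furan-3-yl)acetyl]-2,5,6-trimethyl-3-(triisopropylsilyloxy)cyclohex-3-ene-1-carboxylate (ring as in 4) | CCOC(=O)[C@H]1[C@H](C)C(O[Si](C(C)C)(C(C)C)C(C)C)=C[C@H](C)[C@]1(C)C(=O)Cc1ccoc1 | intermediate
9 | (11S)-hydroxy ester from 8 (not isolated) | CCOC(=O)[C@H]1[C@H](C)C(O[Si](C(C)C)(C(C)C)C(C)C)=C[C@H](C)[C@]1(C)[C@H](Cc1ccoc1)O | intermediate
10 | trans-fused γ-lactone: 3-(furan-3-ylmethyl)-3a,4,7-trimethyl-6-(triisopropylsilyloxy)-3a,4,7,7a-tetrahydroisobenzofuran-1(3H)-one (C1 carbonyl, O on C11, 11S, C20 β, H10 α) | O=C1[C@H]2[C@H](C)C(O[Si](C(C)C)(C(C)C)C(C)C)=C[C@H](C)[C@]2(C)[C@H](Cc3ccoc3)O1 | intermediate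
11 | lactone enone: C6 ketone, C7=C8 with C17 on C8, C5 methyl α (epimerisable) | O=C1[C@H]2[C@H](C)C(=O)C=C(C)[C@]2(C)[C@H](Cc3ccoc3)O1 | intermediate
12 | lithium C5=C6 dienolate of 11 (not isolated) | O=C1[C@H]2C(C)=C([O-])C=C(C)[C@]2(C)[C@H](Cc3ccoc3)O1.[Li+] | intermediate
13 | 5α-ethynyl lactone enone (C19 β) | O=C1[C@H]2[C@@](C#C)(C)C(=O)C=C(C)[C@]2(C)[C@H](Cc3ccoc3)O1 | intermediate
14 | 6β-hydroxy lactol (C1 hemiacetal, anomers; 5α-ethynyl, C7=C8) | OC1[C@H]2[C@@](C#C)(C)[C@@H](O)C=C(C)[C@]2(C)[C@H](Cc3ccoc3)O1 | intermediate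
15 | 6β-acetoxy lactol acetate (anomers) | CC(=O)OC1[C@H]2[C@@](C#C)(C)[C@@H](OC(C)=O)C=C(C)[C@]2(C)[C@H](Cc3ccoc3)O1 | intermediate
16 | 7α,8α-diol of 15 (C17 β) | CC(=O)OC1[C@H]2[C@@](C#C)(C)[C@@H](OC(C)=O)[C@H](O)[C@](C)(O)[C@]2(C)[C@H](Cc3ccoc3)O1 | intermediate
17 | 7α-isobutyrate of 16 (8α-OH free) | CC(=O)OC1[C@H]2[C@@](C#C)(C)[C@@H](OC(C)=O)[C@H](OC(=O)C(C)C)[C@](C)(O)[C@]2(C)[C@H](Cc3ccoc3)O1 | intermediate
18 | lactol (C1 hemiacetal, anomers) with 6β-OAc, 7α-O-isobutyryl, 8α-OH | OC1[C@H]2[C@@](C#C)(C)[C@@H](OC(C)=O)[C@H](OC(=O)C(C)C)[C@](C)(O)[C@]2(C)[C@H](Cc3ccoc3)O1 | intermediate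
19 | open-chain C1 (E)-N,N-dimethylhydrazone with free (11S)-OH (not isolated) | CN(C)/N=C/[C@H]1[C@@](C#C)(C)[C@@H](OC(C)=O)[C@H](OC(=O)C(C)C)[C@](C)(O)[C@]1(C)[C@H](Cc1ccoc1)O | intermediate
20 | C1 (E)-N,N-dimethylhydrazone (11S)-acetate | CN(C)/N=C/[C@H]1[C@@](C#C)(C)[C@@H](OC(C)=O)[C@H](OC(=O)C(C)C)[C@](C)(O)[C@]1(C)[C@H](Cc1ccoc1)OC(C)=O | intermediate
21 | alkynal: ring B with formyl C1 (β) on C10, ethynyl (α) and C19 (β) on C5, 6β-OAc, 7α-O-isobutyryl, 8α-OH/C17 β, C20 β and (11S)-CH(OAc)CH2(3-furyl) (α) on C9 | O=C[C@H]1[C@@](C#C)(C)[C@@H](OC(C)=O)[C@H](OC(=O)C(C)C)[C@](C)(O)[C@]1(C)[C@H](Cc1ccoc1)OC(C)=O | intermediate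
22 | ethylene | C=C | starting material
23 | ring A ketone: 1-oxo-4(18)-ene trans-decalin (H10 α, C19 β), ring B and side chain as in 21 | C=C1CCC(=O)[C@H]2[C@@]1(C)[C@@H](OC(C)=O)[C@H](OC(=O)C(C)C)[C@](C)(O)[C@]2(C)[C@H](Cc1ccoc1)OC(C)=O | intermediate
24 | 1α-alcohol (equatorial OH) | C=C1CC[C@@H](O)[C@H]2[C@@]1(C)[C@@H](OC(C)=O)[C@H](OC(=O)C(C)C)[C@](C)(O)[C@]2(C)[C@H](Cc1ccoc1)OC(C)=O | intermediate
25 | 1α,6β,11-triacetate 7α-isobutyrate with 3-furyl side chain | C=C1CC[C@@H](OC(C)=O)[C@H]2[C@@]1(C)[C@@H](OC(C)=O)[C@H](OC(=O)C(C)C)[C@](C)(O)[C@]2(C)[C@H](Cc1ccoc1)OC(C)=O | intermediate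
26 | furan 15,16-endoperoxide of 25 (not isolated) | C=C1CC[C@@H](OC(C)=O)[C@H]2[C@@]1(C)[C@@H](OC(C)=O)[C@H](OC(=O)C(C)C)[C@](C)(O)[C@]2(C)[C@H](CC1=CC2OOC1O2)OC(C)=O | intermediate
27 | 16-hydroxy-15,16-olide (γ-hydroxybutenolide, C16 epimers) | C=C1CC[C@@H](OC(C)=O)[C@H]2[C@@]1(C)[C@@H](OC(C)=O)[C@H](OC(=O)C(C)C)[C@](C)(O)[C@]2(C)[C@H](CC1=CC(=O)OC1O)OC(C)=O | intermediate
28 | sodium (Z)-16-hydroxy-13-en-15-oate (not isolated) | C=C1CC[C@@H](OC(C)=O)[C@H]2[C@@]1(C)[C@@H](OC(C)=O)[C@H](OC(=O)C(C)C)[C@](C)(O)[C@]2(C)[C@H](C/C(CO)=C/C(=O)[O-])OC(C)=O.[Na+] | intermediate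
29 | CNP0266716.1 | C=C1CC[C@@H](OC(C)=O)[C@H]2[C@@]1(C)[C@@H](OC(C)=O)[C@H](OC(=O)C(C)C)[C@](C)(O)[C@]2(C)[C@H](CC1=CC(=O)OC1)OC(C)=O | target

Total step count: 19. Longest linear sequence: 19 steps (1 to 29); 3, 5 and 22 enter directly as purchased.

Steps most likely to fail

1. Step 15 (proposed new method). Ethylene insertion may lose against trans-hydroacylation to a cyclopentenone, against decarbonylation of the hindered acyl–rhodium hydride, or against vinylidene formation at the terminal alkyne. The fallback uses known chemistry and makes the two ring bonds in separate operations. It sets out from 21: vinylmagnesium bromide with CeCl3 (THF, −78 °C) should give the vinyl carbinol F1, and Dess–Martin oxidation the vinyl ketone F2. Bu3SnH/AIBN (benzene, 80 °C, high dilution) should then effect a stannyl-radical enyne cyclisation, in which the tin radical adds to C18 and the C4 vinyl radical closes 6-endo on C3 of the enone, to give the 18-stannyl ring A ketone F3. Protodestannylation (HCl, Et2O, 0 °C) comes back to the route at 23.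

2. Step 7. Carbon–carbon bond formation at the hindered tertiary enolate carbon may be slow, the reagent may approach from the β face, or the iodane may be consumed by electron transfer from the enolate. The fallback sets out from 11: the same lithium enolate is hydroxymethylated with gaseous formaldehyde (aldol reaction, same α-face approach) to the hydroxymethyl ketone F4. Dess–Martin oxidation gives the non-enolisable keto aldehyde F5, and Colvin homologation with lithiated (trimethylsilyl)diazomethane (THF, −78 °C) converts the formyl group into the ethynyl group, coming back at 13.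

3. Step 16. Thermodynamic control may be lost, with hydrogen delivered from the open α face to give the axial 1β-alcohol (poor stereocontrol at C1). The fallback sets out from 23: NaBH4/CeCl3 (MeOH, −40 °C) is allowed to give the 1β-alcohol F6, which is equilibrated by ruthenium-catalysed hydrogen-transfer epimerisation ((C5Ph5)Ru(CO)2Cl, KOtBu cat., toluene, 50 °C) to the more stable equatorial alcohol, coming back at 24.

Further compounds
F1 | step 15 | vinyl carbinol (C1 epimers) from 21 | C=CC(O)[C@H]1[C@@](C#C)(C)[C@@H](OC(C)=O)[C@H](OC(=O)C(C)C)[C@](C)(O)[C@]1(C)[C@H](Cc1ccoc1)OC(C)=O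
F2 | step 15 | vinyl ketone | C=CC(=O)[C@H]1[C@@](C#C)(C)[C@@H](OC(C)=O)[C@H](OC(=O)C(C)C)[C@](C)(O)[C@]1(C)[C@H](Cc1ccoc1)OC(C)=O
F3 | step 15 | 18-(tributylstannyl) ring A ketone | CCCC[Sn](CCCC)(CCCC)C=C1CCC(=O)[C@H]2[C@@]1(C)[C@@H](OC(C)=O)[C@H](OC(=O)C(C)C)[C@](C)(O)[C@]2(C)[C@H](Cc1ccoc1)OC(C)=O
F4 | step 7 | 5α-(hydroxymethyl) lactone enone | O=C1[C@H]2[C@@](CO)(C)C(=O)C=C(C)[C@]2(C)[C@H](Cc3ccoc3)O1
F5 | step 7 | 5α-formyl lactone enone | O=C1[C@H]2[C@@](C=O)(C)C(=O)C=C(C)[C@]2(C)[C@H](Cc3ccoc3)O1
F6 | step 16 | 1β-alcohol (axial OH) | C=C1CC[C@H](O)[C@H]2[C@@]1(C)[C@@H](OC(C)=O)[C@H](OC(=O)C(C)C)[C@](C)(O)[C@]2(C)[C@H](Cc1ccoc1)OC(C)=O
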